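Numbering used below: ring A is the benzoate ring with positions 1 (CO2Me), 2 (CH3), 3 (H), 4 (OH), 5 (CH2OH) and 6 (ether O); ring B is the phthalide arene with positions 3a (lactone CH2), 4 (CH3), 5 (ether O), 6 and 7 (OH) and 7a (lactone C=O).
Cuts: the two bonds from ring B carbons 3a and 7a to the lactone carbons, together, as a (2+2) of the 3a,7a-aryne with a two-carbon ketene acetal (the lactone C–O bond is re-formed last); the diaryl ether bond at ring A position 6 (SNAr); the carbon substituents at ring A positions 5 and 1 (formylation, carbonylation).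
Enabling feature: the lactone carbons stand on the adjacent ring B carbons 3a and 7a, and 7a has the oxygen-bearing carbon 7 on its other side; this is the pattern a 3-alkoxyaryne gives when it takes up a ketene acetal (acetal carbon beside the oxygen).
Forward order: ring A fluoride (steps 1–3), ring B phenol from coenzyme Q0 (step 4), diaryl ether (step 5), iodide at 3a and triflate at 7a (steps 6–8), four-membered ring by (2+2) (step 9), cleavage of that ring between its two new carbons (step 10), lactone closure last (step 12).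
Oxidation level: the two-carbon partner carries oxygen on both carbons, so carbon 3a receives its carbon at the aldehyde level and a glycol-type cleavage leaves the acid on 7a with no choice of migrating group, which a peracid ring expansion of the parent ketone would not guarantee.
Stereochemistry: the target has none; the sp3 CH centres that appear between steps 9 and 12 are racemic and are erased.

Key step: step 9

Remark on the chemistry: a 2-formylbenzoic acid is written as its ring-closed lactol (3-hydroxyphthalide) tautomer, and tris(trimethylsilyloxy)ethene is taken as a commercial reagent.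

**Route**

Step 1
Reactants: 1 3-fluoro-5-methylanisole
Product: 3 2-fluoro-6-methoxy-4-methylbenzaldehyde, via aryllithium 2 (not isolated)
Conditions: n-BuLi, THF, −78 °C; DMF, −78 °C to rt; 1 M HCl
Reagents that add atoms: N,N-dimethylformamide, CN(C)C=O
Why: Directed ortho-metalation removes the ring proton flanked by fluorine and methoxy, the most acidic one, and formylation of the aryllithium with DMF places the future ring A carbon substituent of position 5 between the future oxygens of positions 4 and 6.

Step 2
Reactants: 3 2-fluoro-6-methoxy-4-methylbenzaldehyde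
Product: 4 3-bromo-2-fluoro-6-methoxy-4-methylbenzaldehyde
Conditions: NBS, DMF, rt
Reagents that add atoms: N-bromosuccinimide, O=C1CCC(=O)N1Br
Why: Electrophilic aromatic bromination should go para to the methoxy group, the strongest donor on the ring, at a position that is also meta to the formyl group, whereas the only other free position is ortho to methoxy and is the less favoured site of an anisole.

Step 3
Reactants: 4 3-bromo-2-fluoro-6-methoxy-4-methylbenzaldehyde
Product: 5 methyl 2-fluoro-3-formyl-4-methoxy-6-methylbenzoate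
Conditions: CO (1 atm), Pd(OAc)2 (cat.), Xantphos, Et3N, MeOH/toluene, 70 °C
Reagents that add atoms: carbon monoxide, [C-]#[O+]; methanol, CO
Why: Palladium-catalysed methoxycarbonylation of the aryl bromide (oxidative addition to zerovalent palladium, CO insertion, methanolysis) tolerates the aldehyde and, with a wide-bite-angle ligand, the two ortho substituents.

Step 4
Reactants: 6 coenzyme Q0 (2,3-dimethoxy-5-methyl-1,4-benzoquinone)
Product: 8 4-hydroxy-2,3-dimethoxy-5-methylphenyl pivalate, via hydroquinone 7 (not isolated)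
Conditions: Na2S2O4, EtOAc/H2O, rt; then PivCl (1.0 equiv), pyridine, CH2Cl2, −40 °C, argon
Reagents that add atoms: pivaloyl chloride, CC(C)(C)C(Cl)=O
Why: Dithionite reduction of the quinone is followed by a site-selective acylation in which the bulky acyl chloride should take the hydroxyl flanked by a ring hydrogen (the future 7a oxygen of ring B) and leave the one flanked by the methyl group (the future ether oxygen at position 5 of ring B) free.

Step 5
Reactants: 8 4-hydroxy-2,3-dimethoxy-5-methylphenyl pivalate; 5 methyl 2-fluoro-3-formyl-4-methoxy-6-methylbenzoate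
Product: 10 methyl 3-formyl-2-(4-hydroxy-2,3-dimethoxy-6-methylphenoxy)-4-methoxy-6-methylbenzoate, via pivalate diaryl ether 9 (not isolated)
Conditions: K2CO3, DMF, 50 °C, argon; then MeOH, 40 °C
Reagents that add atoms: none
Why: Nucleophilic aromatic substitution (addition–elimination) of the ring B phenoxide on a fluoride activated by an ortho formyl and an ortho ester group forms the crowded diaryl ether bond at ring A position 6, and methanolysis of the aryl pivalate in the same basic medium then frees the hydroxyl on carbon 7a of ring B.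

Step 6
Reactants: 10 methyl 3-formyl-2-(4-hydroxy-2,3-dimethoxy-6-methylphenoxy)-4-methoxy-6-methylbenzoate
Product: 11 methyl 3-formyl-2-(4-hydroxy-5-iodo-2,3-dimethoxy-6-methylphenoxy)-4-methoxy-6-methylbenzoate
Conditions: NIS, MeCN, 0 °C
Reagents that add atoms: N-iodosuccinimide, O=C1CCC(=O)N1I
Why: Electrophilic iodination of a phenol at its only free ortho position (carbon 3a of ring B) should outrun attack on ring A, which has no free hydroxyl and carries two carbonyl groups.

Step 7
Reactants: 11 methyl 3-formyl-2-(4-hydroxy-5-iodo-2,3-dimethoxy-6-methylphenoxy)-4-methoxy-6-methylbenzoate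
Product: 12 methyl 3-formyl-2-[5-iodo-2,3-dimethoxy-6-methyl-4-(trifluoromethylsulfonyloxy)phenoxy]-4-methoxy-6-methylbenzoate
Conditions: Tf2O, pyridine, CH2Cl2, 0 °C
Reagents that add atoms: trifluoromethanesulfonic anhydride, O=S(=O)(OS(=O)(=O)C(F)(F)F)C(F)(F)F
Why: O-Sulfonylation of the phenol turns the oxygen on carbon 7a of ring B into the leaving group of the aryne precursor.

Step 8
Reactants: 12 methyl 3-formyl-2-[5-iodo-2,3-dimethoxy-6-methyl-4-(trifluoromethylsulfonyloxy)phenoxy]-4-methoxy-6-methylbenzoate
Product: 13 methyl 3-(dimethoxymethyl)-2-[5-iodo-2,3-dimethoxy-6-methyl-4-(trifluoromethylsulfonyloxy)phenoxy]-4-methoxy-6-methylbenzoate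
Conditions: HC(OMe)3, MeOH, TsOH (cat.), 40 °C; Et3N
Reagents that add atoms: trimethyl orthoformate, COC(OC)OC; methanol, CO
Why: Acid-catalysed acetalisation masks the ring A aldehyde against the organomagnesium species of the next step, while the aryl iodide and triflate are inert to it.

Step 9
Reactants: 13 methyl 3-(dimethoxymethyl)-2-[5-iodo-2,3-dimethoxy-6-methyl-4-(trifluoromethylsulfonyloxy)phenoxy]-4-methoxy-6-methylbenzoate; 14 tris(trimethylsilyloxy)ethene
Product: 17 methyl 3-(dimethoxymethyl)-2-{[4,5-dimethoxy-2-methyl-7,7,8-tris(trimethylsilyloxy)bicyclo[4.2.0]octa-1,3,5-trien-3-yl]oxy}-4-methoxy-6-methylbenzoate (racemic), via arylmagnesium chloride 15 (not isolated), via aryne 16 (not isolated)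
Conditions: iPrMgCl·LiCl (1.1 equiv), 14 (3 equiv), THF, −78 °C to −20 °C; cold aq. NaHCO3; used crude
Reagents that add atoms: none
Why: Iodine–magnesium exchange at carbon 3a of ring B gives arylmagnesium 15, which loses ClMgOTf on warming to give the 3a,7a-aryne 16, and this is trapped at once by the electron-rich alkene 14 in a stepwise, polar formal (2+2) cycloaddition. The nucleophilic CH(OSiMe3) terminus adds to carbon 3a, the aryne carbon remote from the methoxy group at position 7, and the aryl anion left on carbon 7a, stabilised inductively by that oxygen, closes the four-membered ring by 4-exo attack on the bis(silyloxy)carbenium carbon, so both future lactone carbons are bonded in one operation. The closest known reaction type is the regioselective (2+2) cycloaddition of 3-alkoxyarynes, generated from ortho-iodoaryl triflates, with ketene silyl acetals to give alkoxybenzocyclobutenone acetals. The one new stereocentre, the ring CH(OSiMe3), forms racemic under no control and is erased in step 10. The step needs site selectivity (acetal carbon on 7a, CH on 3a), which the 7-methoxy group should secure by distorting the triple bond, the 4-methyl group crowding carbon 3a slightly but not enough to overturn it; chemoselectivity over the ester and acetal rests on the low temperature of the exchange.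

Step 10
Reactants: 17 methyl 3-(dimethoxymethyl)-2-{[4,5-dimethoxy-2-methyl-7,7,8-tris(trimethylsilyloxy)bicyclo[4.2.0]octa-1,3,5-trien-3-yl]oxy}-4-methoxy-6-methylbenzoate (racemic)
Product: 19 methyl 3-formyl-2-[(3-hydroxy-6,7-dimethoxy-4-methyl-1-oxo-1,3-dihydroisobenzofuran-5-yl)oxy]-4-methoxy-6-methylbenzoate (racemic lactol), via hydroxy ketone 18 (not isolated)
Conditions: 1 M HCl, THF, 0 °C; then NaIO4, THF/H2O, rt
Reagents that add atoms: water, O; sodium periodate, [Na+].[O-][I](=O)(=O)=O
Why: Acid hydrolysis strips the silyl ketal, the silyl ether and the dimethyl acetal, and periodate (Malaprade-type) cleavage of the α-hydroxy ketone, whose strained carbonyl group hydrates readily and which cannot enolise without becoming a benzocyclobutadiene, leaves the carboxyl group on carbon 7a and the aldehyde on carbon 3a, which close to the lactol.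

Step 11
Reactants: 19 methyl 3-formyl-2-[(3-hydroxy-6,7-dimethoxy-4-methyl-1-oxo-1,3-dihydroisobenzofuran-5-yl)oxy]-4-methoxy-6-methylbenzoate (racemic lactol)
Product: 20 methyl 3-formyl-4-hydroxy-6-methyl-2-[(3,6,7-trihydroxy-4-methyl-1-oxo-1,3-dihydroisobenzofuran-5-yl)oxy]benzoate (racemic lactol)
Conditions: BCl3 (excess), CH2Cl2, −78 °C to 0 °C; H2O
Reagents that add atoms: none
Why: Lewis-acid ether cleavage with BCl3 should take the methyl ethers at position 4 of ring A and position 7 of ring B through chelation to the neighbouring aldehyde and lactone carbonyl groups, and the one at position 6 of ring B because it is the twisted, most basic member of three adjacent oxygens, whereas the diaryl ether cannot be dealkylated and the methyl ester should survive at or below 0 °C.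

Step 12
Reactants: 20 methyl 3-formyl-4-hydroxy-6-methyl-2-[(3,6,7-trihydroxy-4-methyl-1-oxo-1,3-dihydroisobenzofuran-5-yl)oxy]benzoate (racemic lactol)
Product: 22 NP-007516, via hydroxy acid 21 (not isolated)
Conditions: NaBH4, THF/MeOH, 0 °C, argon; then 1 M HCl to pH 2, rt
Reagents that add atoms: none
Why: Borohydride reduction takes both aldehyde-level carbons (the ring A formyl group and the open formyl carboxylate form of the lactol) but not the methyl ester, and the 2-(hydroxymethyl)benzoic acid lactonises on acidification to the phthalide.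

**Compound list**

1 | 3-fluoro-5-methylanisole | COc1cc(C)cc(F)c1 | starting material
2 | (2-fluoro-6-methoxy-4-methylphenyl)lithium | [Li]c1c(F)cc(C)cc1OC | intermediate
3 | 2-fluoro-6-methoxy-4-methylbenzaldehyde | COc1cc(C)cc(F)c1C=O | intermediate
4 | 3-bromo-2-fluoro-6-methoxy-4-methylbenzaldehyde | COc1cc(C)c(Br)c(F)c1C=O | intermediate
5 | methyl 2-fluoro-3-formyl-4-methoxy-6-methylbenzoate | COC(=O)c1c(C)cc(OC)c(C=O)c1F | intermediate
6 | coenzyme Q0 (2,3-dimethoxy-5-methyl-1,4-benzoquinone) | COC1=C(OC)C(=O)C(C)=CC1=O | starting material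
7 | 2,3-dimethoxy-5-methylbenzene-1,4-diol | COc1c(O)cc(C)c(O)c1OC | intermediate
8 | 4-hydroxy-2,3-dimethoxy-5-methylphenyl pivalate | CC(C)(C)C(=O)Oc1cc(C)c(O)c(OC)c1OC | intermediate
9 | methyl 2-[4-(2,2-dimethylpropanoyloxy)-2,3-dimethoxy-6-methylphenoxy]-3-formyl-4-methoxy-6-methylbenzoate | COC(=O)c1c(C)cc(OC)c(C=O)c1Oc1c(C)cc(OC(=O)C(C)(C)C)c(OC)c1OC | intermediate
10 | methyl 3-formyl-2-(4-hydroxy-2,3-dimethoxy-6-methylphenoxy)-4-methoxy-6-methylbenzoate | COC(=O)c1c(C)cc(OC)c(C=O)c1Oc1c(C)cc(O)c(OC)c1OC | intermediate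
11 | methyl 3-formyl-2-(4-hydroxy-5-iodo-2,3-dimethoxy-6-methylphenoxy)-4-methoxy-6-methylbenzoate | COC(=O)c1c(C)cc(OC)c(C=O)c1Oc1c(C)c(I)c(O)c(OC)c1OC | intermediate
12 | methyl 3-formyl-2-[5-iodo-2,3-dimethoxy-6-methyl-4-(trifluoromethylsulfonyloxy)phenoxy]-4-methoxy-6-methylbenzoate | COC(=O)c1c(C)cc(OC)c(C=O)c1Oc1c(C)c(I)c(OS(=O)(=O)C(F)(F)F)c(OC)c1OC | intermediate
13 | methyl 3-(dimethoxymethyl)-2-[5-iodo-2,3-dimethoxy-6-methyl-4-(trifluoromethylsulfonyloxy)phenoxy]-4-methoxy-6-methylbenzoate | COC(=O)c1c(C)cc(OC)c(C(OC)OC)c1Oc1c(C)c(I)c(OS(=O)(=O)C(F)(F)F)c(OC)c1OC | intermediate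
14 | tris(trimethylsilyloxy)ethene | C[Si](C)(C)OC=C(O[Si](C)(C)C)O[Si](C)(C)C | starting material
15 | arylmagnesium chloride of 13 (MgCl in place of iodine on carbon 3a of ring B) | COC(=O)c1c(C)cc(OC)c(C(OC)OC)c1Oc1c(C)c([Mg]Cl)c(OS(=O)(=O)C(F)(F)F)c(OC)c1OC | intermediate
16 | 3a,7a-aryne of ring B (13 without iodine and triflate) | COC(=O)c1c(C)cc(OC)c(C(OC)OC)c1OC1=C(C)C#CC(OC)=C1OC | intermediate
17 | methyl 3-(dimethoxymethyl)-2-{[4,5-dimethoxy-2-methyl-7,7,8-tris(trimethylsilyloxy)bicyclo[4.2.0]octa-1,3,5-trien-3-yl]oxy}-4-methoxy-6-methylbenzoate (racemic) | COC(=O)c1c(C)cc(OC)c(C(OC)OC)c1Oc1c(C)c2C(O[Si](C)(C)C)C(O[Si](C)(C)C)(O[Si](C)(C)C)c2c(OC)c1OC | intermediate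
18 | methyl 3-formyl-2-[(8-hydroxy-4,5-dimethoxy-2-methyl-7-oxobicyclo[4.2.0]octa-1,3,5-trien-3-yl)oxy]-4-methoxy-6-methylbenzoate (racemic) | COC(=O)c1c(C)cc(OC)c(C=O)c1Oc1c(C)c2C(O)C(=O)c2c(OC)c1OC | intermediate
19 | methyl 3-formyl-2-[(3-hydroxy-6,7-dimethoxy-4-methyl-1-oxo-1,3-dihydroisobenzofuran-5-yl)oxy]-4-methoxy-6-methylbenzoate (racemic lactol) | COC(=O)c1c(C)cc(OC)c(C=O)c1Oc1c(C)c2C(O)OC(=O)c2c(OC)c1OC | intermediate
20 | methyl 3-formyl-4-hydroxy-6-methyl-2-[(3,6,7-trihydroxy-4-methyl-1-oxo-1,3-dihydroisobenzofuran-5-yl)oxy]benzoate (racemic lactol) | COC(=O)c1c(C)cc(O)c(C=O)c1Oc1c(C)c2C(O)OC(=O)c2c(O)c1O | intermediate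
21 | 2,3-dihydroxy-6-(hydroxymethyl)-4-[3-hydroxy-2-(hydroxymethyl)-6-(methoxycarbonyl)-5-methylphenoxy]-5-methylbenzoic acid | COC(=O)c1c(C)cc(O)c(CO)c1Oc1c(C)c(CO)c(C(=O)O)c(O)c1O | intermediate
22 | NP-007516, methyl 2-[(6,7-dihydroxy-4-methyl-1-oxo-1,3-dihydroisobenzofuran-5-yl)oxy]-4-hydroxy-3-(hydroxymethyl)-6-methylbenzoate | COC(=O)c1c(C)cc(O)c(CO)c1Oc1c(C)c2c(c(O)c1O)C(=O)OC2 | target

**Count and risks**

Total step count: 12. Longest linear sequence: 11 steps (steps 1, 2, 3 and 5 to 12, from 3-fluoro-5-methylanisole).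

Steps most likely to fail:

1. Step 9. The aryne may be consumed by other paths (addition of the isopropyl Grignard reagent, silyl transfer to the anion on carbon 7a before ring closure), or the site selectivity may erode because the 4-methyl group of ring B crowds the carbon that must accept the CH(OSiMe3) terminus. The fallback sets out from phenol 10 and returns at lactol 19, installing the two carbons one at a time. Magnesium-mediated ortho-formylation (MgCl2, Et3N, paraformaldehyde, MeCN, reflux) should place a formyl group on carbon 3a, the only free position beside the hydroxyl, giving methyl 3-formyl-2-(5-formyl-4-hydroxy-2,3-dimethoxy-6-methylphenoxy)-4-methoxy-6-methylbenzoate F1. Tf2O and pyridine then give methyl 3-formyl-2-[5-formyl-2,3-dimethoxy-6-methyl-4-(trifluoromethylsulfonyloxy)phenoxy]-4-methoxy-6-methylbenzoate F2. Palladium-catalysed hydroxycarbonylation of the triflate (CO, Pd(OAc)2, 1,3-bis(diphenylphosphino)propane, Et3N, DMF/H2O, 70 °C) puts the carboxyl group on carbon 7a, and the resulting formyl acid is 19.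

2. Step 4. The two hydroxyl groups differ only by an ortho hydrogen against an ortho methyl group, so the mono-acylation may discriminate poorly, and the acyl group may scramble between oxygens in the basic medium of step 5. The fallback sets out from quinone 6 and returns at cycloadduct 17; it tells the hydroxyls apart by acidity and needs no protecting group. Bromination at the one ring CH (bromine, CH2Cl2, then Et3N) gives 2-bromo-5,6-dimethoxy-3-methyl-1,4-benzoquinone F3, which Na2S2O4 reduces to 2-bromo-5,6-dimethoxy-3-methylbenzene-1,4-diol F4. N-Phenyltriflimide with one equivalent of K2CO3 should sulfonylate the more acidic hydroxyl beside bromine, giving 2-bromo-4-hydroxy-5,6-dimethoxy-3-methylphenyl trifluoromethanesulfonate F5. SNAr of the remaining phenol on fluoride 5 (K2CO3, DMF, 40 °C) gives methyl 2-[5-bromo-2,3-dimethoxy-6-methyl-4-(trifluoromethylsulfonyloxy)phenoxy]-3-formyl-4-methoxy-6-methylbenzoate F6, and acetalisation as in step 8 gives methyl 2-[5-bromo-2,3-dimethoxy-6-methyl-4-(trifluoromethylsulfonyloxy)phenoxy]-3-(dimethoxymethyl)-4-methoxy-6-methylbenzoate F7. Bromine–magnesium exchange with iPrMgCl·LiCl (THF, −20 °C) in the presence of 14 then passes through 15 and 16 to 17.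

3. Step 10. The electron-rich, fully substituted ring B may be attacked by the oxidant, or slow cleavage may leave the strained ketol time to rearrange. The fallback sets out from hydroxy ketone 18, isolated after the acid stage alone, and returns at target 22; it replaces the oxidation by a redox-neutral isomerisation. Heating in MeOH/toluene at 90 °C should open the four-membered ring by conrotatory electrocyclic cleavage of the bond between its two sp3 carbons (hydroxyl outward). Methanol adds to the resulting ortho-quinoid ketene to give methyl 3-formyl-2-[5-(hydroxymethyl)-2,3-dimethoxy-4-(methoxycarbonyl)-6-methylphenoxy]-4-methoxy-6-methylbenzoate F8, which lactonises in the flask to methyl 2-[(6,7-dimethoxy-4-methyl-1-oxo-1,3-dihydroisobenzofuran-5-yl)oxy]-3-formyl-4-methoxy-6-methylbenzoate F9. BCl3 as in step 11 gives methyl 2-[(6,7-dihydroxy-4-methyl-1-oxo-1,3-dihydroisobenzofuran-5-yl)oxy]-3-formyl-4-hydroxy-6-methylbenzoate F10, and NaBH4 reduces the remaining aldehyde to give 22.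

**Further compounds**

F1 | step 9 | methyl 3-formyl-2-(5-formyl-4-hydroxy-2,3-dimethoxy-6-methylphenoxy)-4-methoxy-6-methylbenzoate | COC(=O)c1c(C)cc(OC)c(C=O)c1Oc1c(C)c(C=O)c(O)c(OC)c1OC
F2 | step 9 | methyl 3-formyl-2-[5-formyl-2,3-dimethoxy-6-methyl-4-(trifluoromethylsulfonyloxy)phenoxy]-4-methoxy-6-methylbenzoate | COC(=O)c1c(C)cc(OC)c(C=O)c1Oc1c(C)c(C=O)c(OS(=O)(=O)C(F)(F)F)c(OC)c1OC
F3 | step 4 | 2-bromo-5,6-dimethoxy-3-methyl-1,4-benzoquinone | COC1=C(OC)C(=O)C(C)=C(Br)C1=O
F4 | step 4 | 2-bromo-5,6-dimethoxy-3-methylbenzene-1,4-diol | COc1c(O)c(Br)c(C)c(O)c1OC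
F5 | step 4 | 2-bromo-4-hydroxy-5,6-dimethoxy-3-methylphenyl trifluoromethanesulfonate | COc1c(OS(=O)(=O)C(F)(F)F)c(Br)c(C)c(O)c1OC
F6 | step 4 | methyl 2-[5-bromo-2,3-dimethoxy-6-methyl-4-(trifluoromethylsulfonyloxy)phenoxy]-3-formyl-4-methoxy-6-methylbenzoate | COC(=O)c1c(C)cc(OC)c(C=O)c1Oc1c(C)c(Br)c(OS(=O)(=O)C(F)(F)F)c(OC)c1OC
F7 | step 4 | methyl 2-[5-bromo-2,3-dimethoxy-6-methyl-4-(trifluoromethylsulfonyloxy)phenoxy]-3-(dimethoxymethyl)-4-methoxy-6-methylbenzoate | COC(=O)c1c(C)cc(OC)c(C(OC)OC)c1Oc1c(C)c(Br)c(OS(=O)(=O)C(F)(F)F)c(OC)c1OC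
F8 | step 10 | methyl 3-formyl-2-[5-(hydroxymethyl)-2,3-dimethoxy-4-(methoxycarbonyl)-6-methylphenoxy]-4-methoxy-6-methylbenzoate | COC(=O)c1c(C)cc(OC)c(C=O)c1Oc1c(C)c(CO)c(C(=O)OC)c(OC)c1OC
F9 | step 10 | methyl 2-[(6,7-dimethoxy-4-methyl-1-oxo-1,3-dihydroisobenzofuran-5-yl)oxy]-3-formyl-4-methoxy-6-methylbenzoate | COC(=O)c1c(C)cc(OC)c(C=O)c1Oc1c(C)c2COC(=O)c2c(OC)c1OC
F10 | step 10 | methyl 2-[(6,7-dihydroxy-4-methyl-1-oxo-1,3-dihydroisobenzofuran-5-yl)oxy]-3-formyl-4-hydroxy-6-methylbenzoate | COC(=O)c1c(C)cc(O)c(C=O)c1Oc1c(C)c2COC(=O)c2c(O)c1O
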